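## Structural features

The target is a bicyclic aromatic compound without stereocentres, in which a benzene ring (ring A, C3a–C4–C5–C6–C7–C7a) is fused through the C3a–C7a bond to a pyrrole ring (ring B, N1–C2–C3–C3a–C7a) that keeps a free N–H. Its only substituents are three C–Br bonds, two on the adjacent pyrrole carbons C2 and C3 and one on C7, the benzene carbon bonded to C7a and peri to N1. The difficulty is purely positional, because C2 and C3 are the carbons an electrophilic bromine source attacks by itself, whereas C7 is the benzene position of an indole that electrophiles reach last, so this bromine has to descend from a functional group. The 2,3-dibromo-1H-indole unit is the fragile part: it is electron-rich, sensitive to strong acid, light and reducing metals, and its C–Br bonds rule out late steps with zerovalent palladium, organolithium reagents or catalytic hydrogenation. The N–H becomes acidic once the ring carries acyl and halogen groups and can interfere with electrophilic phosphorus or bromine reagents. The key step exploits that C7 is attached to C7a, an α-carbon of the pyrrole, while C3a is a β-carbon: with ring A saturated, a C7 carbonyl is an ordinary 2-acylpyrrole ketone that an acid chain on C3a can install by acylating C7a. In that ketone, once the nitrogen protecting group is removed, the only sp2 C–H bonds are those at C2 and C3, so bromination cannot stray into ring A, and the carbonyl oxygen marks the carbon that will carry the third bromine.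

## Logic of the disconnections

**11 to 10.** No skeletal bond is cut; the C4=C5 double bond of ring A is removed and a hydrogen is returned to each of C4 and C5. This turns the aryl C7–Br bond into a vinyl C7–Br bond on a C6=C7 alkene, which a ketone can deliver. The gain is that direct bromination of the least accessible benzene position is avoided. The forward step must dehydrogenate a CH2–CH2 unit without harming three C–Br bonds or the free N–H of ring B.

**10 to 9.** The C7–Br bond is cut and the C6=C7 double bond is exchanged for a C7=O carbonyl with C6 as CH2. Because C7 sits on C7a, this carbonyl is conjugated with ring B and can be reached by acylation. The third bromine is thereby replaced by an oxygen whose position is fixed by ring construction. The forward step must convert a conjugated carbonyl with an N–H neighbour into a vinyl bromide; the direction of elimination is unambiguous because C6 is the only α-CH2.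

**9 to 7 (through 8).** The C2–Br and C3–Br bonds are cut. In 7 these two carbons carry the only sp2 C–H bonds, so both halogens can be placed without any positional question in ring A. The result is a halogen-free bicyclic ketone. Ring bromination must outrun bromination at C6 next to the ketone and must go to completion at the less reactive C2.

**7 to 6.** The N1–H bond is exchanged for an N1–S bond to a sulfonyl group. That group is needed in the earlier steps to steer the first acylation to the β-carbon and to keep the five-membered ring from polymerising in acid. It has to be removed before bromination because it would deactivate C2 and C3. The forward cleavage must leave the ketone untouched.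

**6 to 4 (through 5).** The C7–C7a bond is cut, which opens ring A to a four-carbon acid chain on C3a. This is the strategic cut: it reduces the bicycle to a monocyclic heteroarene with one side chain and puts the future C7 at the acid carbon. The forward step must have the acyl carbon attacked by the α-carbon next to the chain and not by the β-carbon on its other side, and within the molecule and not between molecules.

**4 to 3.** The two C–H bonds at the chain carbon next to the ring (the future C4) are exchanged for a C=O group. That carbonyl is what an acylation leaves behind, so it exposes the next C–C disconnection. The forward deoxygenation must tolerate a carboxylic acid and a sulfonamide.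

**3 to 1 and 2.** The bond between the ring β-carbon (future C3a) and the ketone carbon (future C4) is cut. This gives two purchasable compounds, of which 2 supplies all four carbons C4 to C7 in the correct oxidation pattern. The forward acylation must go to the β-carbon of 1 and not to its α-carbon, which calls for AlCl3 in excess.

## Other disconnections considered

Alternative 1: The cut removes C3a–C4 and C7–C7a together, so that all of ring A is added as a four-carbon diene to the C3a–C7a edge of a five-membered nitrogen ring. In the forward key step 3-bromo-2H-pyran-2-one A1 and tert-butyl 2,3-dihydro-1H-pyrrole-1-carboxylate A2 would combine in a Diels–Alder reaction, followed on heating by loss of CO2 in a retro-[4+2] step. The product would be racemic tert-butyl cis-7-bromo-2,3,3a,7a-tetrahydro-1H-indole-1-carboxylate A3.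

- In favour: the step is convergent and forms two C–C bonds and ring A in one operation from A1 and A2. The polarisation of the partners (the nucleophilic β-carbon of A2 to C6 of A1, the nitrogen-bearing carbon of A2 to the bromine-bearing C3 of A1) should place bromine on the carbon that becomes C7. On this point the alternative is better than the chosen plan, because the C7–Br bond is bought with A1 and not made from a carbonyl group.
- Against: A3 still needs dehydrogenation of the cyclohexadiene, oxidation of the five-membered ring to a pyrrole and removal of the carbamate. At the temperature of CO2 extrusion A3 could aromatise the wrong way, by β-elimination of the carbamate nitrogen from C7a (opening ring B) or by loss of HBr. Both pyrrole bromines would then be introduced on an aromatic indole whose ring A carries C–H bonds, so their position rests on intrinsic reactivity alone.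
- Comparison: both plans build ring A onto an existing nitrogen ring, here by a pericyclic two-bond process and in the chosen plan by a polar one-bond closure. The two stereocentres at C3a and C7a of A3 are made only to be destroyed, whereas the chosen plan makes none. The count of operations should be equal to or slightly lower than seven, so on step economy the alternative is at least the equal. It is weaker in thermal robustness and in control over the C2 and C3 bromination.

Alternative 2: The cut is C3–C3a, closing ring B as a lactam. Starting from 2,6-dibromoaniline A4, N-(2,6-dibromophenyl)-N-(4-methoxybenzyl)acetamide A5 would be prepared. In the forward key step zerovalent palladium (for instance from Pd(OAc)2 and a bulky phosphine, with NaOtBu) would insert into one of the two equivalent C–Br bonds of A5 and the amide enolate would be arylated. The product would be 7-bromo-1-(4-methoxybenzyl)indolin-2-one A6.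

- In favour: the symmetry of A5 removes any positional question, since whichever bromide reacts, the other one ends at C7. The lactam carbonyl of A6 is a latent C2–Br (oxindoles give 2-bromoindoles with POBr3), and C3 of a 2-bromoindole is the only pyrrole carbon left for N-bromosuccinimide. In positional control this plan is the equal of the chosen one. It is better in that ring A is aromatic from the start and no dehydrogenation is needed.
- Against: A6 keeps an aryl bromide and has a more acidic CH2 than A5, so the catalyst could insert into the remaining C–Br bond and arylate the oxindole enolate. The nitrogen of A4 is flanked by two ortho bromines and should be hard to alkylate and acylate. The 4-methoxybenzyl group would have to be removed from an indole nitrogen in the presence of acid- and oxidant-sensitive C–Br bonds, which is the weakest point.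
- Comparison: the step count would be about six, which equals the chosen plan. The key step is catalytic organometallic chemistry with a chemoselectivity problem between A5 and A6. The chosen plan uses no transition metal and brings in every bromine after the last C–C bond is formed.

Alternative 3: The cut is N1–C2 together with C3–Br. From 2-bromo-6-iodoaniline A7, N-[2-bromo-6-(bromoethynyl)phenyl]-4-methylbenzenesulfonamide A8 would be made. In the forward key step N-bromosuccinimide would deliver positive bromine to the alkyne of A8 and the sulfonamide nitrogen would close in the 5-endo-dig mode onto the bromine-bearing alkyne carbon. The product would be 2,3,7-tribromo-1-tosylindole A9, one desulfonylation away from the target.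

- In favour: all three bromines are in their final positions in A9, one from the arene of A7, one from the bromoalkyne and one from the reagent. No redox adjustment is needed and the endgame is a single step. In positional certainty and in the number of steps after the key step this plan is better than the chosen one.
- Against: a 1-bromoalkyne is a poor π-nucleophile towards positive bromine, and the sulfonamide nitrogen of A8 is a weak nucleophile crowded by the ortho bromine. N-Bromination, or bromination of the arene para to nitrogen, could compete. The 5-endo-dig aminohalogenation is well supported for alkyl- and aryl-substituted alkynes but much less so for haloalkynes. Making A8 from A7 requires a coupling at C–I in the presence of C–Br, then sulfonylation and alkyne bromination. Cleavage of the sulfonyl group from A9 must avoid nucleophilic attack at C2–Br.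
- Comparison: the overall count from A7 should be about five to six steps, equal to or better than seven. The alternative concentrates its risk in one thinly supported cyclisation, whereas each step of the chosen plan belongs to a well-populated reaction class. The price of the chosen plan is the conversion of the ketone into the bromide.

Key step: step 3

Remark on the chemistry: positions are numbered as in indole throughout (the carbonyl carbon of 6 is C7, the ring-fusion carbons are C3a and C7a). The first bromine in step 5 is assumed to enter at C3; a 2-bromo isomer formed alongside would converge on the same dibromide 9.

## Route

Step 1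
Reactants: 1 1-tosyl-1H-pyrrole [1-(4-methylphenyl)sulfonylpyrrole]; 2 succinic anhydride
Product: 3 4-oxo-4-(1-tosyl-1H-pyrrol-3-yl)butanoic acid
Conditions: AlCl3 (3 equiv), ClCH2CH2Cl, 0 °C to rt; then ice/aq. HCl
Reagents that add atoms: none
Why: Friedel–Crafts acylation with a cyclic anhydride (first step of a Haworth sequence): with excess AlCl3 a 1-arylsulfonylpyrrole is acylated at the β-carbon, so the four-carbon chain is fixed to the carbon that becomes C3a. The keto acid formed is deactivated, which should prevent a second acylation.

Step 2
Reactants: 3 4-oxo-4-(1-tosyl-1H-pyrrol-3-yl)butanoic acid
Product: 4 4-(1-tosyl-1H-pyrrol-3-yl)butanoic acid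
Conditions: Et3SiH (3 equiv), CF3CO2H, rt to 50 °C
Reagents that add atoms: none
Why: Ionic hydrogenation of a heteroaryl ketone: protonation, hydride transfer from Et3SiH, ionisation of the pyrrolylic carbinol (or of the γ-lactone it may form with the acid) to a cation stabilised through the ring nitrogen, and a second hydride transfer give the CH2 group. The carboxylic acid and the sulfonamide are inert to Et3SiH in CF3CO2H.

Step 3
Reactants: 4 4-(1-tosyl-1H-pyrrol-3-yl)butanoic acid
Product: 6 1-tosyl-1,4,5,6-tetrahydro-7H-indol-7-one, via mixed anhydride 5 (not isolated)
Conditions: (CF3CO)2O (3 equiv), CH2Cl2 (0.05 M), 0 °C to rt
Reagents that add atoms: trifluoroacetic anhydride, O=C(OC(=O)C(F)(F)F)C(F)(F)F (its trifluoroacetyl group is present in 5 only and is lost again on ring closure)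
Why: Trifluoroacetic anhydride turns the carboxylic acid into the mixed anhydride 5, in which the alkanoyl carbonyl is activated because trifluoroacetate is a good leaving group. The pyrrole α-carbon next to the tether (future C7a) attacks that acyl carbon and gives a σ-complex, which rearomatises by loss of a proton while trifluoroacetate departs; the new bond is C7–C7a. The closest known reaction type is the ring-closing acylation of the Haworth sequence, an intramolecular Friedel–Crafts acylation, in the metal-free variant in which carboxylic acids and trifluoroacetic anhydride acylate 1-sulfonylpyrroles at the α-position. The six-membered carbocycle closes in the 6-exo-trig mode with respect to the acyl carbon, the former pyrrole C2=C3 bond becoming the ring-fusion bond C7a=C3a. No stereocentre is formed. The selectivity required is attack by the α-carbon and not by the β-carbon on the other side of the tether, which would close an equally sized ring to an isoindolone; it should be secured by the intrinsic α-preference of a 1-sulfonylpyrrole when no AlCl3 is present. The remote α-carbon cannot reach the acyl group, and working at high dilution should keep intermolecular acylation at that position in check.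

Step 4
Reactants: 6 1-tosyl-1,4,5,6-tetrahydro-7H-indol-7-one
Product: 7 1,4,5,6-tetrahydro-7H-indol-7-one
Conditions: NaOH (2 M aq., 3 equiv), MeOH, rt to 50 °C; then aq. NH4Cl
Reagents that add atoms: none
Why: Alkaline N-desulfonylation: hydroxide attacks the sulfonyl sulfur and the anion of a 2-acylpyrrole is a good leaving group, so cleavage should be complete under mild conditions that do not affect the ketone.

Step 5
Reactants: 7 1,4,5,6-tetrahydro-7H-indol-7-one
Product: 9 2,3-dibromo-1,4,5,6-tetrahydro-7H-indol-7-one, via 3-bromo ketone 8 (not isolated)
Conditions: NBS (2.1 equiv), THF, 0 °C to rt, dark
Reagents that add atoms: N-bromosuccinimide, O=C1CCC(=O)N1Br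
Why: Electrophilic aromatic bromination of a 2-acylpyrrole, the reaction type that gives 4,5-dibromopyrrole-2-carbonyl compounds: both free ring carbons take up bromine, C3 first (not conjugated with the acyl group) and C2 second. Ring A is saturated and the tosyl group is gone, so no other sp2 C–H exists, and without acid or light the enol and radical pathways to bromination at C6 or C4 should stay slow.

Step 6
Reactants: 9 2,3-dibromo-1,4,5,6-tetrahydro-7H-indol-7-one
Product: 10 2,3,7-tribromo-4,5-dihydro-1H-indole
Conditions: P(OPh)3 (1.2 equiv), Br2 (1.15 equiv), CH2Cl2, −60 °C; then Et3N (1.3 equiv) and 9, −60 °C to reflux; aq. NaHCO3 work-up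
Reagents that add atoms: bromine, BrBr (used as the triphenyl phosphite dibromide formed from it in the flask)
Why: Ketone-to-vinyl-bromide conversion with the triphenyl phosphite–bromine reagent, as used for cyclic aryl ketones: the carbonyl oxygen attacks phosphorus, bromide adds to C7, triphenyl phosphate leaves to give a bromocarbenium ion stabilised by the pyrrole, and Et3N removes a proton from C6, the only α-CH2. C2 and C3 already carry bromine, so the electrophilic reagent finds no ring C–H, and the product is taken on at once because an α-bromovinylpyrrole is sensitive to aqueous acid.

Step 7
Reactants: 10 2,3,7-tribromo-4,5-dihydro-1H-indole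
Product: 11 2,3,7-tribromo-1H-indole (target)
Conditions: DDQ (1.2 equiv), toluene, 80 °C
Reagents that add atoms: none
Why: Quinone dehydrogenation of a dihydroarene: DDQ abstracts hydride from C4 or C5, both of which give cations stabilised by the pyrrole and the C6=C7 double bond, and loss of the neighbouring proton completes the benzene ring. Aromatisation is the driving force and DDQ does not touch C–Br bonds.

## Compound list

1 | 1-tosyl-1H-pyrrole | Cc1ccc(cc1)S(=O)(=O)n1cccc1 | starting material
2 | succinic anhydride | O=C1CCC(=O)O1 | starting material
3 | 4-oxo-4-(1-tosyl-1H-pyrrol-3-yl)butanoic acid | Cc1ccc(cc1)S(=O)(=O)n1ccc(c1)C(=O)CCC(=O)O | intermediate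
4 | 4-(1-tosyl-1H-pyrrol-3-yl)butanoic acid | Cc1ccc(cc1)S(=O)(=O)n1ccc(CCCC(=O)O)c1 | intermediate
5 | 4-(1-tosyl-1H-pyrrol-3-yl)butanoic trifluoroacetic anhydride (mixed anhydride) | Cc1ccc(cc1)S(=O)(=O)n1ccc(CCCC(=O)OC(=O)C(F)(F)F)c1 | intermediate (not isolated)
6 | 1-tosyl-1,4,5,6-tetrahydro-7H-indol-7-one | Cc1ccc(cc1)S(=O)(=O)n1ccc2CCCC(=O)c21 | intermediate
7 | 1,4,5,6-tetrahydro-7H-indol-7-one | O=C1CCCc2cc[nH]c12 | intermediate
8 | 3-bromo-1,4,5,6-tetrahydro-7H-indol-7-one | O=C1CCCc2c(Br)c[nH]c12 | intermediate (not isolated)
9 | 2,3-dibromo-1,4,5,6-tetrahydro-7H-indol-7-one | O=C1CCCc2c(Br)c(Br)[nH]c12 | intermediate
10 | 2,3,7-tribromo-4,5-dihydro-1H-indole | BrC1=CCCc2c(Br)c(Br)[nH]c12 | intermediate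
11 | 2,3,7-tribromo-1H-indole | Brc1[nH]c2c(Br)cccc2c1Br | target

## Step count and least certain steps

Total step count: 7. Longest linear sequence: 7 steps (from 1 and 2 to 11); the route is linear.

**Step 6.** Phosphorylation or bromination at the acidic N–H, activation that ends in loss of the N–H proton instead of the C6 proton, and hydrolysis of the α-bromovinylpyrrole back to the ketone during work-up are the likely failures. The cause is that the carbonyl is a vinylogous amide with an N–H beside it. The fallback runs the ketone-to-arene sequence while nitrogen still carries the sulfonyl group and introduces the pyrrole bromines last. It sets out from 6: P(OPh)3, Br2 and Et3N in CH2Cl2 would give 7-bromo-1-tosyl-4,5-dihydro-1H-indole F1, DDQ in toluene would aromatise it to 7-bromo-1-tosyl-1H-indole F2, and NaOH in MeOH/THF at reflux would free 7-bromo-1H-indole F3. N-Bromosuccinimide (2 equiv) on silica gel in CH2Cl2 would then brominate C3, giving 3,7-dibromo-1H-indole F4 without isolation, and then C2. The detour comes back to the route at 11. It gives up the positional control by the saturated ring and relies instead on the preference of indole for reaction in its pyrrole ring.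

**Step 3 (key step).** Slow ring closure is the main danger, because the attacking α-carbon is deactivated by the sulfonyl group and lies between it and the tether. Slow closure would open the way to intermolecular acylation at the unhindered remote α-carbon or to closure at the β-carbon. The fallback cyclises the unprotected pyrrole, whose α-carbon is far more nucleophilic. It sets out from 4: NaOH in aqueous MeOH at reflux would remove the sulfonyl group to give 4-(1H-pyrrol-3-yl)butanoic acid F5, and cyclodehydration of this acid in polyphosphoric acid at about 80 °C would form the same C7–C7a bond. The detour comes back to the route at 7, with the step count unchanged because the desulfonylation is only moved forward.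

**Step 7.** Sluggish hydride abstraction from a ring system made electron-poor by three bromines, or oxidative degradation of the N–H pyrrole by the quinone, may intervene. The fallback replaces hydride abstraction by bromination and dehydrobromination. It sets out from 10: N-bromosuccinimide (1 equiv) with a catalytic amount of AIBN in PhCF3 at 80 °C would brominate the allylic C5 position by a radical chain. The resulting 2,3,5,7-tetrabromo-4,5-dihydro-1H-indole F6 (racemic, not isolated) would lose HBr across C4–C5 under the same conditions. The detour comes back to the route at 11.

**Step 2.** The reduction may stall after the first hydride transfer, through lactonisation of the carbinol with the acid, if the sulfonylated pyrrole does not stabilise the cation well enough for the C–O bond to ionise. Partial reduction of the pyrrole ring is a lesser concern. The fallback is a desulfurisation that involves no carbocation. It sets out from 3: ethane-1,2-dithiol and BF3·OEt2 in CH2Cl2 would give 3-[2-(1-tosyl-1H-pyrrol-3-yl)-1,3-dithiolan-2-yl]propanoic acid F7, and Raney Ni in EtOH would replace both C–S bonds by C–H. The detour comes back to the route at 4.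

## Further compounds

F1 | step 6 | 7-bromo-1-tosyl-4,5-dihydro-1H-indole | Cc1ccc(cc1)S(=O)(=O)n1ccc2CCC=C(Br)c21
F2 | step 6 | 7-bromo-1-tosyl-1H-indole | Cc1ccc(cc1)S(=O)(=O)n1ccc2cccc(Br)c21
F3 | step 6 | 7-bromo-1H-indole | Brc1cccc2cc[nH]c12
F4 | step 6 | 3,7-dibromo-1H-indole | Brc1c[nH]c2c(Br)cccc12
F5 | step 3 | 4-(1H-pyrrol-3-yl)butanoic acid | OC(=O)CCCc1cc[nH]c1
F6 | step 7 | 2,3,5,7-tetrabromo-4,5-dihydro-1H-indole (racemic) | BrC1=CC(Br)Cc2c(Br)c(Br)[nH]c12
F7 | step 2 | 3-[2-(1-tosyl-1H-pyrrol-3-yl)-1,3-dithiolan-2-yl]propanoic acid | Cc1ccc(cc1)S(=O)(=O)n1ccc(c1)C1(CCC(=O)O)SCCS1
A1 | alternative 1 | 3-bromo-2H-pyran-2-one | O=C1OC=CC=C1Br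
A2 | alternative 1 | tert-butyl 2,3-dihydro-1H-pyrrole-1-carboxylate | CC(C)(C)OC(=O)N1CCC=C1
A3 | alternative 1 | tert-butyl cis-7-bromo-2,3,3a,7a-tetrahydro-1H-indole-1-carboxylate (racemic, one enantiomer drawn) | CC(C)(C)OC(=O)N1CC[C@H]2C=CC=C(Br)[C@@H]12
A4 | alternative 2 | 2,6-dibromoaniline | Nc1c(Br)cccc1Br
A5 | alternative 2 | N-(2,6-dibromophenyl)-N-(4-methoxybenzyl)acetamide | CC(=O)N(Cc1ccc(OC)cc1)c1c(Br)cccc1Br
A6 | alternative 2 | 7-bromo-1-(4-methoxybenzyl)indolin-2-one | COc1ccc(CN2C(=O)Cc3cccc(Br)c32)cc1
A7 | alternative 3 | 2-bromo-6-iodoaniline | Nc1c(Br)cccc1I
A8 | alternative 3 | N-[2-bromo-6-(bromoethynyl)phenyl]-4-methylbenzenesulfonamide | Cc1ccc(cc1)S(=O)(=O)Nc1c(Br)cccc1C#CBr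
A9 | alternative 3 | 2,3,7-tribromo-1-tosylindole | Cc1ccc(cc1)S(=O)(=O)n1c(Br)c(Br)c2cccc(Br)c21
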